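Target as read from the SMILES: a dibenzo[b,f]oxepine fused at C10/C11 to a 3,4-dihydro-2H-pyran. Both pyran stereocentres are S, and the 3′-OH is cis to the 4-methylpent-3-enyl chain.

## Retrosynthetic overview
1. Target ⇒ desilylation ⇒ the ring-A prenyl C–C bond, made last on the complete tetracycle by aromatic Claisen [3,3] rearrangement of a 3-O-(1,1-dimethylallyl) ether, which is carried as its propargyl ether.
2. Pyran ring ⇒ cyclodehydration of the tertiary OH onto the C10 ketone. The C11–CH2 bond ⇒ oxepinone enolate plus a terminal epoxide.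
3. The epoxide carries both stereocentres: the quaternary carbon is bought in (S)-linalool, and the carbinol carbon comes from OH-directed epoxidation of its vinyl group.
4. Oxepinone ⇒ Friedel–Crafts acylation ⇒ Ullmann diaryl ether of two bought arenes. The ketone then differentiates the two phenols.
5. Ring order: arenes A and B (bought) → oxepine → pyran.

**Assumption:** (S)-(+)-linalool (coriandrol, the coriander-oil terpene) is purchasable in ≥95 % ee.

**Locants:** dibenzo[b,f]oxepine numbering is used for the tricycle (O5; C10 on ring B; C11 on ring A). Primed locants are used for the pyran (O1′, C2′ quaternary, C3′ carbinol, C4′ CH2).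

## Route

Step 1
Reactants: 1 (S)-(+)-linalool
Product: 2 (2S)-6-methyl-2-[(2S)-oxiran-2-yl]hept-5-en-2-ol
Conditions: VO(acac)2 (2 mol %), t-BuOOH (1.3 equiv, decane), toluene, 0 °C → rt; SiO2 separation from the epoxide-carbon epimer
Reagents that add atoms: tert-butyl hydroperoxide, CC(C)(C)OO
Why: In this vanadium-catalysed hydroxyl-directed epoxidation the V-alkoxide of the tertiary allylic OH delivers oxygen to the adjacent vinyl group faster than to the remote trisubstituted alkene, and the new stereocentre is induced only by the bought carbinol centre, whose Me/CH2R difference is small (dr about 1:1 to 2:1 expected), so the (S,S) isomer is isolated by chromatography.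

Step 2
Reactants: 3 2-(2-bromo-4-methoxyphenyl)acetic acid; 4 3-methoxyphenol
Product: 5 2-[4-methoxy-2-(3-methoxyphenoxy)phenyl]acetic acid
Conditions: CuCl (10 mol %), K2CO3 (3 equiv), diglyme, 140 °C; then aq HCl
Reagents that add atoms: none
Why: This is an Ullmann diaryl ether coupling in which the ortho-CH2CO2K group assists copper insertion into the C–Br bond, and no other halide or free phenol is present.

Step 3
Reactants: 5 2-[4-methoxy-2-(3-methoxyphenoxy)phenyl]acetic acid
Product: 6 3,7-dimethoxydibenzo[b,f]oxepin-10(11H)-one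
Conditions: PPA, 90 °C
Reagents that add atoms: none
Why: This intramolecular Friedel–Crafts acylation closes the seven-membered ring at the ring-B position para to OMe and ortho to the ether oxygen, the only activated site within reach.

Step 4
Reactants: 6 3,7-dimethoxydibenzo[b,f]oxepin-10(11H)-one
Product: 7 3,7-dihydroxydibenzo[b,f]oxepin-10(11H)-one
Conditions: BBr3 (4 equiv), CH2Cl2, −78 °C → rt; then H2O
Reagents that add atoms: none
Why: Lewis-acid aryl methyl ether cleavage (SN2 of bromide on the O-complexed methyl) is run here because the diaryl ether and ketone survive it and no acid-sensitive group has yet been introduced.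

Step 5
Reactants: 7 3,7-dihydroxydibenzo[b,f]oxepin-10(11H)-one
Product: 8 3-hydroxy-7-(triisopropylsilyloxy)dibenzo[b,f]oxepin-10(11H)-one
Conditions: TIPSCl (1.05 equiv), Et3N (1.1 equiv), THF–DMF, −10 °C
Reagents that add atoms: triisopropylsilyl chloride, CC(C)[Si](Cl)(C(C)C)C(C)C
Why: In this chemoselective O-silylation the 7-OH, para to the ketone, is a vinylogous acid about 1.5–2 pKa units stronger than the 3-OH, so with one equivalent of amine base only its phenoxide is present and gets silylated.

Step 6
Reactants: 8 3-hydroxy-7-(triisopropylsilyloxy)dibenzo[b,f]oxepin-10(11H)-one; 9 3-chloro-3-methylbut-1-yne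
Product: 10 3-(2-methylbut-3-yn-2-yloxy)-7-(triisopropylsilyloxy)dibenzo[b,f]oxepin-10(11H)-one
Conditions: DBU (1.3 equiv), CuCl2·2H2O (1 mol %), MeCN, 0 °C
Reagents that add atoms: none
Why: In this copper-catalysed propargylic etherification the remaining phenoxide captures the tertiary propargylic electrophile at oxygen, while C11 is too hindered to take a tertiary carbon.

Step 7
Reactants: 10 3-(2-methylbut-3-yn-2-yloxy)-7-(triisopropylsilyloxy)dibenzo[b,f]oxepin-10(11H)-one; 2 (2S)-6-methyl-2-[(2S)-oxiran-2-yl]hept-5-en-2-ol (1.3 equiv)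
Product: 11 11-[(2S,3S)-2,3-dihydroxy-3,7-dimethyloct-6-en-1-yl]-3-(2-methylbut-3-yn-2-yloxy)-7-(triisopropylsilyloxy)dibenzo[b,f]oxepin-10(11H)-one (C11 epimers)
Conditions: t-BuOK (0.3 equiv), DMF, 60 °C
Reagents that add atoms: none
Why: In this base-catalysed SN2 epoxide opening the aryl- and aroyl-stabilised C11 enolate attacks the unhindered CH2 terminus and the alkoxide formed regenerates the enolate, so neither C–O stereocentre is touched, the enolate is too weak a base to trigger Payne rearrangement, and the new C11 centre is erased in step 9.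

Step 8
Reactants: 11 diol ketone from step 7
Product: 12 11-[(2S,3S)-2-(tert-butyldimethylsilyloxy)-3-hydroxy-3,7-dimethyloct-6-en-1-yl]-3-(2-methylbut-3-yn-2-yloxy)-7-(triisopropylsilyloxy)dibenzo[b,f]oxepin-10(11H)-one (C11 epimers)
Conditions: TBSCl (1.5 equiv), imidazole (3 equiv), DMAP (cat.), DMF, rt → 40 °C
Reagents that add atoms: tert-butyldimethylsilyl chloride, CC(C)(C)[Si](C)(C)Cl
Why: This selective silylation takes the secondary OH and leaves the tertiary OH untouched, which blocks the competing five-membered (dihydrofuran) ring closure in the next step.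

Step 9
Reactants: 12 TBS-protected hydroxy ketone
Product: 14 tetracyclic pyrano-fused dibenzoxepine enol ether (2′S 3′S; 3′-OTBS; 3-O-CMe2C≡CH; 7-OTIPS), via cyclic hemiketal 13 (not isolated)
Conditions: PPTS (15 mol %), 4 Å MS, toluene, 80 °C
Reagents that add atoms: none
Why: In this acid-catalysed cyclodehydration (intramolecular ketalisation then loss of water) only the free tertiary OH can add to the C10 ketone, the enol ether conjugated with both arenes is the sink, both C11 epimers converge, and no C–O bond at C2′ or C3′ is broken, so both stereocentres are retained.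

Step 10
Reactants: 14 tetracyclic propargyl ether
Product: 17 tetracyclic 2-prenyl-3-phenol (2′S 3′S; 3′-OTBS; 7-OTIPS), via dimethylallyl aryl ether 15 (not isolated), via ortho-dienone 16 (not isolated)
Conditions: H2 (1 atm), Lindlar cat., quinoline, toluene, rt; filter; then 115 °C, 12 h
Reagents that add atoms: none
Why: Lindlar semihydrogenation stops at the 1,1-dimethylallyl ether, which on heating undergoes the aromatic Claisen [3,3]-sigmatropic rearrangement to the ortho-dienone and tautomerises, forming the aryl–CH2 bond of the prenyl group at C2 (the ortho site para to O5) in preference to the flanked C4 site (about 3–5:1 expected, isomers separated) without touching any stereocentre.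

Step 11
Reactants: 17 tetracyclic 2-prenyl-3-phenol
Product: 18 target CNP0185870.1
Conditions: TBAF (3 equiv), AcOH (3 equiv), THF, 0 °C → rt
Reagents that add atoms: none
Why: This buffered fluoride desilylation removes the aryl TIPS and the secondary TBS groups under near-neutral conditions, so the enol ether cannot exchange between the 3′-OH and O1′ and the prenyl phenol cannot cyclise.

## Compound list
1 | (S)-(+)-linalool, (3S)-3,7-dimethylocta-1,6-dien-3-ol | CC(C)=CCC[C@](C)(O)C=C | starting material
2 | (2S)-6-methyl-2-[(2S)-oxiran-2-yl]hept-5-en-2-ol | CC(C)=CCC[C@](C)(O)[C@@H]1CO1 | intermediate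
3 | 2-(2-bromo-4-methoxyphenyl)acetic acid | COc1ccc(CC(=O)O)c(Br)c1 | starting material
4 | 3-methoxyphenol | COc1cccc(O)c1 | starting material
5 | 2-[4-methoxy-2-(3-methoxyphenoxy)phenyl]acetic acid | COc1cccc(Oc2cc(OC)ccc2CC(=O)O)c1 | intermediate
6 | 3,7-dimethoxydibenzo[b,f]oxepin-10(11H)-one | O=C1Cc2ccc(OC)cc2Oc2cc(OC)ccc12 | intermediate
7 | 3,7-dihydroxydibenzo[b,f]oxepin-10(11H)-one | O=C1Cc2ccc(O)cc2Oc2cc(O)ccc12 | intermediate
8 | 3-hydroxy-7-(triisopropylsilyloxy)dibenzo[b,f]oxepin-10(11H)-one | O=C1Cc2ccc(O)cc2Oc2cc(O[Si](C(C)C)(C(C)C)C(C)C)ccc12 | intermediate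
9 | 3-chloro-3-methylbut-1-yne | CC(C)(Cl)C#C | starting material
10 | 3-(2-methylbut-3-yn-2-yloxy)-7-(triisopropylsilyloxy)dibenzo[b,f]oxepin-10(11H)-one | O=C1Cc2ccc(OC(C)(C)C#C)cc2Oc2cc(O[Si](C(C)C)(C(C)C)C(C)C)ccc12 | intermediate
11 | 11-[(2S,3S)-2,3-dihydroxy-3,7-dimethyloct-6-en-1-yl] derivative of 10 (C11 epimers) | CC(C)=CCC[C@](C)(O)[C@@H](O)CC1C(=O)c2ccc(O[Si](C(C)C)(C(C)C)C(C)C)cc2Oc2cc(OC(C)(C)C#C)ccc12 | intermediate
12 | secondary O-TBS ether of 11 (C11 epimers) | CC(C)=CCC[C@](C)(O)[C@@H](O[Si](C)(C)C(C)(C)C)CC1C(=O)c2ccc(O[Si](C(C)C)(C(C)C)C(C)C)cc2Oc2cc(OC(C)(C)C#C)ccc12 | intermediate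
13 | cyclic hemiketal (O1′ bound to C10; C10-OH; C10/C11 mixtures) | CC(C)=CCC[C@]1(C)OC2(O)C(C[C@@H]1O[Si](C)(C)C(C)(C)C)c1ccc(OC(C)(C)C#C)cc1Oc1cc(O[Si](C(C)C)(C(C)C)C(C)C)ccc12 | intermediate
14 | tetracyclic enol ether, 2′S,3′S, 3′-OTBS, 3-O-(2-methylbut-3-yn-2-yl), 7-OTIPS | CC(C)=CCC[C@]1(C)OC2=C(C[C@@H]1O[Si](C)(C)C(C)(C)C)c1ccc(OC(C)(C)C#C)cc1Oc1cc(O[Si](C(C)C)(C(C)C)C(C)C)ccc12 | intermediate
15 | 3-O-(2-methylbut-3-en-2-yl) ether of the tetracycle | CC(C)=CCC[C@]1(C)OC2=C(C[C@@H]1O[Si](C)(C)C(C)(C)C)c1ccc(OC(C)(C)C=C)cc1Oc1cc(O[Si](C(C)C)(C(C)C)C(C)C)ccc12 | intermediate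
16 | ring-A cyclohexa-2,4-dienone (C3=O; C2 sp3 with H and prenyl) | CC(C)=CCC[C@]1(C)OC2=C(C[C@@H]1O[Si](C)(C)C(C)(C)C)C1=CC(CC=C(C)C)C(=O)C=C1Oc1cc(O[Si](C(C)C)(C(C)C)C(C)C)ccc12 | intermediate
17 | tetracycle with 2-prenyl, 3-OH, 3′-OTBS, 7-OTIPS (2′S,3′S) | CC(C)=CCC[C@]1(C)OC2=C(C[C@@H]1O[Si](C)(C)C(C)(C)C)c1cc(CC=C(C)C)c(O)cc1Oc1cc(O[Si](C(C)C)(C(C)C)C(C)C)ccc12 | intermediate
18 | CNP0185870.1 (2′S,3′S) | CC(C)=CCC[C@]1(C)OC2=C(C[C@@H]1O)c1cc(CC=C(C)C)c(O)cc1Oc1cc(O)ccc12 | target

## Step count
- Total steps: 11.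
- Longest linear sequence: 10 steps (3/4 → 18, steps 2–11). Step 1 is a one-step side branch that joins at step 7.

## Steps most likely to fail

**Step 1.** The only control element distinguishes CH3 from CH2R, so the dr will be near 1:1 and the wanted (S,S) epoxide may even be the minor isomer. Some oxidation of the 6,7-alkene, leading to linalool oxides, is also possible.

The fallback buys the carbinol CH centre instead and sets the quaternary centre from it. It uses no intermediate of the route: it replaces 1 by a bought ester, and it comes back at 2.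
- Methyl (S)-2,2-dimethyl-1,3-dioxolane-4-carboxylate F1 is converted with MeNHOMe·HCl/i-PrMgCl into the Weinreb amide F2.
- MeMgBr then gives the methyl ketone F3.
- 4-Methylpent-3-enylmagnesium bromide (from 5-bromo-2-methylpent-2-ene) is added with MgBr2·OEt2 in Et2O/CH2Cl2 at −78 °C. It attacks the Cram chelate from the side of the α-hydrogen and gives the (S,S) tertiary alcohol F4.
- Aqueous AcOH frees the triol F5.
- TsCl/pyridine sulfonylates only the primary OH, giving the primary tosylate F6.
- K2CO3/MeOH closes F6 to 2 with the C–O bond at the stereocentre intact.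

**Step 7.** A stabilised, hindered enolate may open the epoxide too slowly at a temperature the para-acyl aryl TIPS ether tolerates. O-alkylation or lactol formation could also complicate step 8.

The fallback changes the union to an SN2 alkylation with an already protected halide. It sets out from 2 and 10 and comes back at 12.
- LiI/AcOH in THF opens 2 at the terminus to give the (2R,3S)-1-iodo-3,7-dimethyloct-6-ene-2,3-diol F7.
- TBSOTf/2,6-lutidine at −78 °C silylates only the secondary OH, giving the iodide F8.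
- The potassium enolate of 10 (KHMDS, 1.0 equiv, THF–DMF, rt → 45 °C) is too weakly basic to deprotonate the tertiary OH. It displaces iodide and gives 12 directly, so 11 is skipped.

**Step 9.** A tertiary alcohol adding to a hindered, electron-rich aryl ketone may stall, or may need acid strong enough to endanger the tertiary carbinol.

The fallback splits the ring closure into ketal formation and an aprotic elimination. It sets out from 12 and comes back at 14.
- HC(OMe)3 and PPTS in MeOH at rt trap the ketone as the cyclic mixed methyl ketal F9, in which the internal tertiary OH has replaced one methoxy group.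
- TMSOTf/i-Pr2NEt in CH2Cl2 at −20 → 0 °C then removes the remaining methoxy group with loss of H-11, giving enol ether 14.

## Further compounds
F1 | step 1 | methyl (S)-2,2-dimethyl-1,3-dioxolane-4-carboxylate (bought) | COC(=O)[C@@H]1COC(C)(C)O1
F2 | step 1 | (S)-N-methoxy-N,2,2-trimethyl-1,3-dioxolane-4-carboxamide | CON(C)C(=O)[C@@H]1COC(C)(C)O1
F3 | step 1 | 1-[(S)-2,2-dimethyl-1,3-dioxolan-4-yl]ethanone | CC(=O)[C@@H]1COC(C)(C)O1
F4 | step 1 | (2S)-2-[(4S)-2,2-dimethyl-1,3-dioxolan-4-yl]-6-methylhept-5-en-2-ol | CC(C)=CCC[C@](C)(O)[C@@H]1COC(C)(C)O1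
F5 | step 1 | (2S,3S)-3,7-dimethyloct-6-ene-1,2,3-triol | CC(C)=CCC[C@](C)(O)[C@@H](O)CO
F6 | step 1 | (2S,3S)-2,3-dihydroxy-3,7-dimethyloct-6-en-1-yl 4-methylbenzenesulfonate | CC(C)=CCC[C@](C)(O)[C@@H](O)COS(=O)(=O)c1ccc(C)cc1
F7 | step 7 | (2R,3S)-1-iodo-3,7-dimethyloct-6-ene-2,3-diol | CC(C)=CCC[C@](C)(O)[C@@H](O)CI
F8 | step 7 | (2R,3S)-2-(tert-butyldimethylsilyloxy)-1-iodo-3,7-dimethyloct-6-en-3-ol | CC(C)=CCC[C@](C)(O)[C@@H](O[Si](C)(C)C(C)(C)C)CI
F9 | step 9 | cyclic mixed methyl ketal of 12 (C10: OMe and O1′; C10/C11 mixtures) | CC(C)=CCC[C@]1(C)OC2(OC)C(C[C@@H]1O[Si](C)(C)C(C)(C)C)c1ccc(OC(C)(C)C#C)cc1Oc1cc(O[Si](C(C)C)(C(C)C)C(C)C)ccc12
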